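**Strategy**

Ampelopsin B is cut at the bond between C3 of the dihydrobenzofuran (the methine that also carries ring B, the second dioxygenated benzo ring) and C3a of ring A, the resorcinol ring fused to the furan. This bond belongs to both the seven-membered ring and the dihydrofuran; C3 is the β-carbon of a latent 4-hydroxystilbene and C3a lies ortho and para to the ring A oxygens. One iron-mediated phenol oxidation of an unprotected hexaphenol, a 2-substituted resveratrol with a chiral 1-aryl-2-(3,5-dihydroxyphenyl)ethyl arm, should therefore close both rings and set C2 and C3 under control of the single existing stereocentre, which comes from a phosphoric acid-catalysed transfer hydrogenation.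

Key step: step 7

Assumption: the (R)-configured phosphoric acid of step 5 is taken to deliver the (S) centre of 13; if the sense of induction proves opposite, its mirror image is used.

**Route**

Step 1
Reactants: 1 2-bromo-3,5-dimethoxybenzaldehyde; 2 diethyl (4-methoxybenzyl)phosphonate
Product: 3 (E)-2-bromo-1,5-dimethoxy-3-(4-methoxystyryl)benzene
Conditions: KOtBu, THF, 0 °C to rt
Reagents that add atoms: none
Why: Horner–Wadsworth–Emmons olefination, in which the benzylic phosphonate anion adds to the aldehyde and the thermodynamically controlled elimination gives the (E)-stilbene while the ortho bromide is untouched.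

Step 2
Reactants: 3 (E)-2-bromo-1,5-dimethoxy-3-(4-methoxystyryl)benzene; 4 4-[(tert-butyldimethylsilyl)oxy]benzaldehyde
Product: 6 rac-[4-(tert-butyldimethylsilyloxy)phenyl]{2,4-dimethoxy-6-[(E)-4-methoxystyryl]phenyl}methanol, via aryllithium 5 (not isolated)
Conditions: n-BuLi, THF, −78 °C; then 4, −78 to 0 °C; then H2O
Reagents that add atoms: none
Why: Bromine–lithium exchange at −78 °C is faster than carbolithiation of the stilbene and the aryllithium adds 1,2 to the aldehyde (the aryl silyl ether is inert at this temperature); the carbinol centre forms as a racemate and is removed in step 3.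

Step 3
Reactants: 6 rac-[4-(tert-butyldimethylsilyloxy)phenyl]{2,4-dimethoxy-6-[(E)-4-methoxystyryl]phenyl}methanol
Product: 7 [4-(tert-butyldimethylsilyloxy)phenyl]{2,4-dimethoxy-6-[(E)-4-methoxystyryl]phenyl}methanone
Conditions: Dess–Martin periodinane, CH2Cl2, rt
Reagents that add atoms: none
Why: Dess–Martin oxidation of a secondary diaryl carbinol to the benzophenone under neutral conditions that leave the stilbene and the aryl silyl ether untouched.

Step 4
Reactants: 7 [4-(tert-butyldimethylsilyloxy)phenyl]{2,4-dimethoxy-6-[(E)-4-methoxystyryl]phenyl}methanone; 8 3,5-dimethoxybenzyl chloride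
Product: 11 rac-4-[1-{2,4-dimethoxy-6-[(E)-4-methoxystyryl]phenyl}-2-(3,5-dimethoxyphenyl)-1-hydroxyethyl]phenol, via Grignard reagent 9 (not isolated), via chloromagnesium alkoxide 10 (not isolated)
Conditions: 8, Mg, THF, 0 °C; then 7, THF, −20 °C to rt; then Bu4NF, rt; then aq. NH4Cl
Reagents that add atoms: none
Why: Grignard 1,2-addition of a reactive benzylic magnesium reagent to a non-enolisable diaryl ketone, followed in the same flask by fluoride cleavage of the aryl silyl ether; the tertiary carbinol centre is racemic and is erased through the planar quinone methide in step 5, so partial dehydration of 11 on handling is of no consequence.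

Step 5
Reactants: 11 rac-4-[1-{2,4-dimethoxy-6-[(E)-4-methoxystyryl]phenyl}-2-(3,5-dimethoxyphenyl)-1-hydroxyethyl]phenol
Product: 13 4-[(1S)-1-{2,4-dimethoxy-6-[(E)-4-methoxystyryl]phenyl}-2-(3,5-dimethoxyphenyl)ethyl]phenol, via para-quinone methide 12 (not isolated)
Conditions: (R)-3,3′-bis(2,4,6-triisopropylphenyl)-1,1′-binaphthyl-2,2′-diyl hydrogen phosphate (5 mol %), diethyl 2,6-dimethyl-1,4-dihydropyridine-3,5-dicarboxylate (Hantzsch ester, 1.5 equiv), 4 Å molecular sieves, CH2Cl2, rt
Reagents that add atoms: none
Why: Organocatalytic asymmetric transfer hydrogenation of an in situ para-quinone methide: the chiral phosphoric acid ionises the para-hydroxybenzylic alcohol to 12, binds its carbonyl oxygen and the N–H of the Hantzsch ester, and directs hydride to one face of the exocyclic carbon, whose two substituents (a twisted, doubly ortho-substituted aryl group and a benzyl group) differ strongly in shape, which sets the (S) centre; hydride transfer inside the ion pair should outrun attack of the ortho styryl group, which would give an unstabilised benzylic cation.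

Step 6
Reactants: 13 4-[(1S)-1-{2,4-dimethoxy-6-[(E)-4-methoxystyryl]phenyl}-2-(3,5-dimethoxyphenyl)ethyl]phenol
Product: 14 5-[(2S)-2-{2,4-dihydroxy-6-[(E)-4-hydroxystyryl]phenyl}-2-(4-hydroxyphenyl)ethyl]benzene-1,3-diol
Conditions: BBr3 (8 equiv), CH2Cl2, −78 °C to rt; then H2O, 0 °C
Reagents that add atoms: none
Why: Lewis acid cleavage of the five aryl methyl ethers with BBr3 (coordination at oxygen, bromide attack at methyl), a method that tolerates electron-rich stilbenes of the resveratrol type; the stereocentre carries no leaving group and is not touched.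

Step 7
Reactants: 14 5-[(2S)-2-{2,4-dihydroxy-6-[(E)-4-hydroxystyryl]phenyl}-2-(4-hydroxyphenyl)ethyl]benzene-1,3-diol
Product: 16 ampelopsin B, via para-quinone methide 15 (not isolated)
Conditions: FeCl3·6H2O (2.2 equiv, added over 2 h), acetone, 1 mM, rt, exclusion of light
Reagents that add atoms: none
Why: Two equivalents of trivalent iron take two electrons and two protons from 14: the 4-hydroxystilbene phenol, the most easily oxidised of the six, gives a phenoxyl radical with spin on the styryl carbon next to ring B, this carbon bonds to an ortho carbon of the tethered resorcinol ring A, ring A rearomatises, and the para-quinone methide 15 so formed is trapped by the adjacent ring A hydroxyl. The closest known reaction type is the biomimetic oxidative coupling of 4-hydroxystilbenes with FeCl3·6H2O, in which the same stilbene carbon bonds to a resorcinol ortho carbon and the quinone methide closes to a 2,3-diaryl-2,3-dihydrobenzofuran; here it runs within one molecule. The seven-membered carbocycle closes in a 7-exo-trig mode (ring A carbon onto the proximal styryl carbon, the distal carbon staying outside the ring as the quinone methide carbon) and the dihydrofuran closes by 5-exo-trig oxa-1,6-addition. The new ring-fusion methine is controlled by the existing (S) centre: its 4-hydroxyphenyl group should sit pseudo-axial to avoid the peri oxygen of ring B, and only attack on the styryl face that places the new methine hydrogen on the same side leads to the boat in which the C–C(O) arm is coplanar with ring A as the furan requires; the oxygen-bearing carbon is set trans to ring B under thermodynamic control, because the quinone methide closure is reversible in the HCl that forms. The step needs chemoselective oxidation (the product has no hydroxystilbene left and should not be oxidised further), one site on ring A (the two ortho carbons are equivalent by the local symmetry of the 3,5-dihydroxybenzyl group and the carbon between the hydroxyls cannot reach) and ring closure in preference to dimerisation, which high dilution and slow addition of the oxidant should secure.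

**Compound list**

1 | 2-bromo-3,5-dimethoxybenzaldehyde | O=Cc1cc(OC)cc(OC)c1Br | starting material
2 | diethyl (4-methoxybenzyl)phosphonate | CCOP(=O)(Cc1ccc(OC)cc1)OCC | starting material
3 | (E)-2-bromo-1,5-dimethoxy-3-(4-methoxystyryl)benzene | COc1ccc(/C=C/c2cc(OC)cc(OC)c2Br)cc1 | intermediate
4 | 4-[(tert-butyldimethylsilyl)oxy]benzaldehyde | CC(C)(C)[Si](C)(C)Oc1ccc(C=O)cc1 | starting material
5 | {2,4-dimethoxy-6-[(E)-4-methoxystyryl]phenyl}lithium | COc1ccc(/C=C/c2cc(OC)cc(OC)c2[Li])cc1 | intermediate (not isolated)
6 | rac-[4-(tert-butyldimethylsilyloxy)phenyl]{2,4-dimethoxy-6-[(E)-4-methoxystyryl]phenyl}methanol | COc1ccc(/C=C/c2cc(OC)cc(OC)c2C(O)c2ccc(O[Si](C)(C)C(C)(C)C)cc2)cc1 | intermediate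
7 | [4-(tert-butyldimethylsilyloxy)phenyl]{2,4-dimethoxy-6-[(E)-4-methoxystyryl]phenyl}methanone | COc1ccc(/C=C/c2cc(OC)cc(OC)c2C(=O)c2ccc(O[Si](C)(C)C(C)(C)C)cc2)cc1 | intermediate
8 | 3,5-dimethoxybenzyl chloride | COc1cc(CCl)cc(OC)c1 | starting material
9 | (3,5-dimethoxybenzyl)magnesium chloride | COc1cc(C[Mg]Cl)cc(OC)c1 | intermediate (not isolated)
10 | chloromagnesium alkoxide of rac-1-[4-(tert-butyldimethylsilyloxy)phenyl]-1-{2,4-dimethoxy-6-[(E)-4-methoxystyryl]phenyl}-2-(3,5-dimethoxyphenyl)ethanol | COc1ccc(/C=C/c2cc(OC)cc(OC)c2C(O[Mg]Cl)(Cc2cc(OC)cc(OC)c2)c2ccc(O[Si](C)(C)C(C)(C)C)cc2)cc1 | intermediate (not isolated)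
11 | rac-4-[1-{2,4-dimethoxy-6-[(E)-4-methoxystyryl]phenyl}-2-(3,5-dimethoxyphenyl)-1-hydroxyethyl]phenol | COc1ccc(/C=C/c2cc(OC)cc(OC)c2C(O)(Cc2cc(OC)cc(OC)c2)c2ccc(O)cc2)cc1 | intermediate
12 | 4-[1-{2,4-dimethoxy-6-[(E)-4-methoxystyryl]phenyl}-2-(3,5-dimethoxyphenyl)ethylidene]cyclohexa-2,5-dien-1-one | COc1ccc(/C=C/c2cc(OC)cc(OC)c2C(Cc2cc(OC)cc(OC)c2)=C2C=CC(=O)C=C2)cc1 | intermediate (not isolated)
13 | 4-[(1S)-1-{2,4-dimethoxy-6-[(E)-4-methoxystyryl]phenyl}-2-(3,5-dimethoxyphenyl)ethyl]phenol | Oc1ccc([C@@H](c2c(OC)cc(OC)cc2/C=C/c2ccc(OC)cc2)Cc2cc(OC)cc(OC)c2)cc1 | intermediate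
14 | 5-[(2S)-2-{2,4-dihydroxy-6-[(E)-4-hydroxystyryl]phenyl}-2-(4-hydroxyphenyl)ethyl]benzene-1,3-diol | Oc1ccc([C@@H](c2c(O)cc(O)cc2/C=C/c2ccc(O)cc2)Cc2cc(O)cc(O)c2)cc1 | intermediate
15 | seven-membered-ring para-quinone methide (dibenzocycloheptadiene with the ring-fusion methine carrying a CH= group bonded to cyclohexa-2,5-dien-4-one; ring A hydroxyls free) | Oc1ccc([C@@H]2Cc3cc(O)cc(O)c3[C@H](c3cc(O)cc(O)c32)C=C2C=CC(=O)C=C2)cc1 | intermediate (not isolated)
16 | ampelopsin B, (S) at all three stereocentres | Oc1ccc([C@@H]2Cc3cc(O)cc4c3[C@H](c3cc(O)cc(O)c32)[C@@H](c2ccc(O)cc2)O4)cc1 | target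

**Count and risks**

Total step count: 7. Longest linear sequence: 7 steps (1 → 3 → 6 → 7 → 11 → 13 → 14 → 16).

The three steps most likely to fail:

1. Step 7. Bimolecular radical–radical coupling of the stilbene phenoxyl radical (dimerisation and oligomerisation) may outrun the seven-membered ring closure, and facial selectivity at the new ring-fusion methine relative to the existing centre may be low. The fallback sets out from 13 and returns at 16. Intramolecular oxidative Heck (Fujiwara–Moritani) alkenylation of the electron-rich ring A with divalent palladium (Pd(OAc)2 10 mol %, ethyl nicotinate, 1,4-benzoquinone, tert-amyl alcohol/AcOH, 80 °C) would palladate ring A ortho to the CH2 group and add across the stilbene in the 7-exo mode. After β-hydride elimination this would give the dibenzocycloheptene with an exocyclic 4-methoxybenzylidene group F1. BBr3 (CH2Cl2, −78 °C to rt) would then cleave the five methyl ethers to the hexaphenol alkene F2. The HBr formed (or HCl in MeOH) would protonate the exocyclic alkene at the ring-fusion carbon, and the flanking ring A hydroxyl would add to the 4-hydroxybenzylic cation. This is the known acid-mediated cyclisation of ortho-vinylphenols to dihydrobenzofurans and would give 16 with both new centres under thermodynamic control.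

2. Step 5. Enantiofacial discrimination in the hydride transfer may be poor, because the hydroxyl that anchors the catalyst is remote from the reacting carbon and that carbon carries a twisted, doubly ortho-substituted aryl group. The fallback sets out from 11 and returns at 13. Reduction with an achiral acid (diphenyl hydrogen phosphate, the same Hantzsch ester, CH2Cl2, rt) would give the racemic triarylethane F3. Preparative chromatography on a chiral stationary phase (amylose tris(3,5-dimethylphenylcarbamate), supercritical CO2/MeOH) would then deliver 13 by resolution instead of asymmetric catalysis.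

3. Step 4. 1,2-Addition to the doubly ortho-substituted ketone may be slow, so that homocoupling of the benzylic Grignard reagent or electron-transfer reduction of the ketone takes over. The fallback sets out from 4, 9 and 5 and returns at 10 (and so at 11); it reverses the order of bond formation. Grignard reagent 9 would add to the unhindered aldehyde 4 (THF, 0 °C; aq. NH4Cl) to give the secondary alcohol F4, and Dess–Martin oxidation would give the deoxybenzoin F5. Aryllithium 5, transmetalated with anhydrous CeCl3 (THF, −78 °C) to the weakly basic arylcerium dichloride F6, would add to F5 without enolisation to give 10, which is desilylated with Bu4NF as in step 4.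

Further compounds
F1 | step 7 | 4-[(10S)-2,4,7,9-tetramethoxy-5-(4-methoxybenzylidene)-10,11-dihydro-5H-dibenzo[a,d][7]annulen-10-yl]phenol (anisyl group cis to ring B) | Oc1ccc([C@@H]2Cc3cc(OC)cc(OC)c3/C(=C/c3ccc(OC)cc3)c3cc(OC)cc(OC)c32)cc1
F2 | step 7 | (10S)-5-(4-hydroxybenzylidene)-10-(4-hydroxyphenyl)-10,11-dihydro-5H-dibenzo[a,d][7]annulene-2,4,7,9-tetrol | Oc1ccc([C@@H]2Cc3cc(O)cc(O)c3/C(=C/c3ccc(O)cc3)c3cc(O)cc(O)c32)cc1
F3 | step 5 | rac-4-[1-{2,4-dimethoxy-6-[(E)-4-methoxystyryl]phenyl}-2-(3,5-dimethoxyphenyl)ethyl]phenol | Oc1ccc(C(c2c(OC)cc(OC)cc2/C=C/c2ccc(OC)cc2)Cc2cc(OC)cc(OC)c2)cc1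
F4 | step 4 | rac-1-[4-(tert-butyldimethylsilyloxy)phenyl]-2-(3,5-dimethoxyphenyl)ethanol | COc1cc(CC(O)c2ccc(O[Si](C)(C)C(C)(C)C)cc2)cc(OC)c1
F5 | step 4 | 1-[4-(tert-butyldimethylsilyloxy)phenyl]-2-(3,5-dimethoxyphenyl)ethanone | COc1cc(CC(=O)c2ccc(O[Si](C)(C)C(C)(C)C)cc2)cc(OC)c1
F6 | step 4 | dichloro{2,4-dimethoxy-6-[(E)-4-methoxystyryl]phenyl}cerium | COc1ccc(/C=C/c2cc(OC)cc(OC)c2[Ce](Cl)Cl)cc1
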